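**Assumption:** 4‑bromopent‑4‑enoic acid, pent‑1‑en‑4‑yne, bis(pinacolato)borylmethane, vinyl bromide (THF solution) and (R)‑TRIP are treated as catalogue items.

## Retrosynthetic overview

1. Final bond: the diene C(sp2)–C(sp2) bond, by Suzuki coupling of cyclic (Z)‑alkenylboronic hemiester 12 with 2‑bromoalkene carbamate 14; no protecting groups are used.
2. Key step: one chiral‑phosphoric‑acid‑catalysed allylboration of aldehyde 8 with the gem‑diboryl allyl reagent 11 forms the carbinol C–C bond, the (R)‑stereocentre and the (Z)‑olefin together, and leaves boron as the coupling handle.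
3. Aldehyde 8 comes from ester 7 (DIBAL); its skipped (Z)‑diene comes from Cu‑mediated alkynylation of chloromethylthiazole 4 followed by Lindlar reduction.
4. Ring order: the thiazole is made first (Hantzsch, step 2); a transient 1,2‑oxaborinine ring forms in step 7 and is opened in step 9.

## Route

**Step 1**
Reactants: 1, ethyl 2‑cyano‑2‑methylpropanoate
Product: 2, ethyl 3‑amino‑2,2‑dimethyl‑3‑thioxopropanoate
Conditions: (EtO)2P(S)SH (1.5 equiv), H2O (2 equiv), 80 °C
Reagents that add atoms: O,O‑diethyl dithiophosphate, CCOP(=S)(S)OCC (sulfur)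
Why: Thiolysis of a nitrile to a primary thioamide under mildly acidic conditions, which the hindered ethyl ester survives.

**Step 2**
Reactants: 2, thioamide; 3, 1,3‑dichloroacetone
Product: 4, ethyl 2‑[4‑(chloromethyl)‑1,3‑thiazol‑2‑yl]‑2‑methylpropanoate
Conditions: EtOH, reflux, 6 h; then aq. NaHCO3
Reagents that add atoms: 3, 1,3‑dichloroacetone, O=C(CCl)CCl
Why: Hantzsch thiazole synthesis (S‑alkylation, N‑condensation on the ketone, dehydration) gives the 2,4‑disubstituted thiazole with a CH2Cl handle at C4.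

**Step 3**
Reactants: 4, chloromethylthiazole; 5, pent‑1‑en‑4‑yne (2 equiv)
Product: 6, ethyl 2‑[4‑(hex‑5‑en‑2‑yn‑1‑yl)‑1,3‑thiazol‑2‑yl]‑2‑methylpropanoate
Conditions: CuI (1 equiv), NaI (1 equiv), Cs2CO3 (1.5 equiv), DMF, rt, 16 h
Reagents that add atoms: 5, pent‑1‑en‑4‑yne, C=CCC#C
Why: Copper‑acetylide C(sp)–C(sp3) coupling with a heterobenzylic halide (in situ Finkelstein to the iodide), mild enough at rt to avoid allene isomerisation.

**Step 4**
Reactants: 6, skipped enyne
Product: 7, ethyl 2‑{4‑[(2Z)‑hexa‑2,5‑dien‑1‑yl]‑1,3‑thiazol‑2‑yl}‑2‑methylpropanoate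
Conditions: H2 (1 atm, stopped at 1.0 equiv), Lindlar catalyst, quinoline, EtOAc, 0 °C to rt
Reagents that add atoms: none (H2 only)
Why: Lindlar syn‑semihydrogenation sets the (Z)‑olefin, and the poisoned catalyst reduces the alkyne much faster than the terminal vinyl group.

**Step 5**
Reactants: 7, ester
Product: 8, 2‑{4‑[(2Z)‑hexa‑2,5‑dien‑1‑yl]‑1,3‑thiazol‑2‑yl}‑2‑methylpropanal
Conditions: DIBAL‑H (1.15 equiv), CH2Cl2, −78 °C; Rochelle salt
Reagents that add atoms: none
Why: Partial ester reduction, where the neopentyl, thiazole‑N‑chelated tetrahedral aluminate persists at −78 °C and gives the non‑enolisable aldehyde on work‑up.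

**Step 6**
Reactants: 9, bis(pinacolato)borylmethane; 10, vinyl bromide
Product: 11, 2,2'‑(prop‑2‑ene‑1,1‑diyl)bis(4,4,5,5‑tetramethyl‑1,3,2‑dioxaborolane)
Conditions: LiTMP, THF, 0 °C; ZnBr2, 0 °C to rt; then 10, Pd(PPh3)4 (5 mol%), THF, rt to 50 °C (sealed)
Reagents that add atoms: 10, vinyl bromide, C=CBr
Why: Negishi coupling of the (diborylmethyl)zinc halide with an alkenyl bromide forms the C–C bond through zinc and keeps both C–B bonds.

**Step 7 (key step)**
Reactants: 8, aldehyde; 11, α‑boryl allylboronate (1.3 equiv)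
Product: 12, (6R)‑6‑(2‑{4‑[(2Z)‑hexa‑2,5‑dien‑1‑yl]‑1,3‑thiazol‑2‑yl}propan‑2‑yl)‑2‑hydroxy‑5,6‑dihydro‑2H‑1,2‑oxaborinine. This is the cyclised form of the (R,Z)‑δ‑boryl homoallylic alcohol; pinacol is released on work‑up.
Conditions: (R)‑TRIP (10 mol%), 4 Å MS, toluene, −45 to −20 °C, 48 h; aq. NaHCO3 work‑up
Reagents that add atoms: 11, C=CC(B1OC(C)(C)C(C)(C)O1)B1OC(C)(C)C(C)(C)O1 (C3 unit and boron); water, O (B–OH)
Why: Chiral‑phosphoric‑acid‑catalysed allylboration through a closed chair transition state, in which (R)‑TRIP directs Re‑face attack on the aldehyde to give the (R)‑carbinol (the same sense as with allyl‑Bpin), and the non‑reacting Bpin sits axial to avoid the pinacol of the reacting boron, which gives the (Z)‑alkenylboron that is then locked as the six‑membered B–O ring.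

**Step 8**
Reactants: 13, 4‑bromopent‑4‑enoic acid
Product: 14, methyl N‑(3‑bromobut‑3‑en‑1‑yl)carbamate
Conditions: DPPA, Et3N, toluene, 85 °C, 2 h; then MeOH, 70 °C
Reagents that add atoms: diphenylphosphoryl azide, [N-]=[N+]=NP(=O)(Oc1ccccc1)Oc1ccccc1 (nitrogen); methanol, CO (OMe)
Why: Curtius rearrangement to the isocyanate and trapping with methanol gives the methyl carbamate directly, and the vinyl bromide is inert to these conditions.

**Step 9**
Reactants: 12, cyclic (Z)‑alkenylboronic hemiester; 14, 2‑bromoalkene carbamate (1.3 equiv)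
Product: 15, mycothiazole
Conditions: Pd(PPh3)4 (5 mol%), K3PO4 (3 equiv), degassed THF/H2O (5:1), 45 °C, dark
Reagents that add atoms: 14, C=C(Br)CCNC(=O)OC
Why: Suzuki–Miyaura coupling proceeds with retention at both sp2 carbons, so the ring‑enforced (Z)‑geometry is carried into the 2‑substituted (Z)‑1,3‑diene as the oxaborinine opens to release the free (R)‑alcohol; the carbamate N–H, thiazole and skipped diene tolerate the mild aqueous base.

## Compound list

1 | ethyl 2‑cyano‑2‑methylpropanoate | CCOC(=O)C(C)(C)C#N | starting material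
2 | ethyl 3‑amino‑2,2‑dimethyl‑3‑thioxopropanoate | CCOC(=O)C(C)(C)C(N)=S | intermediate
3 | 1,3‑dichloroacetone | O=C(CCl)CCl | starting material
4 | ethyl 2‑[4‑(chloromethyl)‑1,3‑thiazol‑2‑yl]‑2‑methylpropanoate | CCOC(=O)C(C)(C)c1nc(CCl)cs1 | intermediate
5 | pent‑1‑en‑4‑yne | C=CCC#C | starting material
6 | ethyl 2‑[4‑(hex‑5‑en‑2‑yn‑1‑yl)‑1,3‑thiazol‑2‑yl]‑2‑methylpropanoate | CCOC(=O)C(C)(C)c1nc(CC#CCC=C)cs1 | intermediate
7 | ethyl 2‑{4‑[(2Z)‑hexa‑2,5‑dien‑1‑yl]‑1,3‑thiazol‑2‑yl}‑2‑methylpropanoate | CCOC(=O)C(C)(C)c1nc(C/C=C\CC=C)cs1 | intermediate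
8 | 2‑{4‑[(2Z)‑hexa‑2,5‑dien‑1‑yl]‑1,3‑thiazol‑2‑yl}‑2‑methylpropanal | O=CC(C)(C)c1nc(C/C=C\CC=C)cs1 | intermediate
9 | bis(pinacolato)borylmethane | CC1(C)OB(CB2OC(C)(C)C(C)(C)O2)OC1(C)C | starting material
10 | vinyl bromide | C=CBr | starting material
11 | 2,2'‑(prop‑2‑ene‑1,1‑diyl)bis(4,4,5,5‑tetramethyl‑1,3,2‑dioxaborolane) | C=CC(B1OC(C)(C)C(C)(C)O1)B1OC(C)(C)C(C)(C)O1 | intermediate
12 | (6R)‑6‑(2‑{4‑[(2Z)‑hexa‑2,5‑dien‑1‑yl]‑1,3‑thiazol‑2‑yl}propan‑2‑yl)‑2‑hydroxy‑5,6‑dihydro‑2H‑1,2‑oxaborinine | C=CC/C=C\Cc1csc(C(C)(C)[C@H]2CC=CB(O)O2)n1 | intermediate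
13 | 4‑bromopent‑4‑enoic acid | C=C(Br)CCC(=O)O | starting material
14 | methyl N‑(3‑bromobut‑3‑en‑1‑yl)carbamate | C=C(Br)CCNC(=O)OC | intermediate
15 | mycothiazole, methyl N‑[(4Z,7R)‑7‑hydroxy‑8‑{4‑[(2Z)‑hexa‑2,5‑dien‑1‑yl]‑1,3‑thiazol‑2‑yl}‑8‑methyl‑3‑methylidenenon‑4‑en‑1‑yl]carbamate | C=CC/C=C\Cc1csc(C(C)(C)[C@H](O)C/C=C\C(=C)CCNC(=O)OC)n1 | target

## Summary

Total steps: 9.
Longest linear sequence: 7 (steps 1, 2, 3, 4, 5, 7, 9; compounds 1 → 2 → 4 → 6 → 7 → 8 → 12 → 15).

**Three steps most likely to fail, each with a fallback that changes the approach**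

1. **Step 7.** The neopentyl aldehyde is hindered and the basic thiazole nitrogen can hydrogen‑bond to the phosphoric acid, which may erode rate, ee or Z‑selectivity. The sense of induction is assigned by analogy and must be confirmed (Mosher ester); (S)‑TRIP gives the antipode.
 Fallback: switch to alkyne logic. Reagent‑controlled asymmetric propargylation of 8 with a tartrate‑derived allenylboronate gives the (R)‑homopropargylic alcohol; Sonogashira coupling with 14 gives the enyne; Zn(Cu/Ag) semireduction gives the (Z)‑diene.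

2. **Step 9.** Transmetalation of the cyclic hemiester may be slow, and Z→E isomerisation or protodeboronation could compete.
 Fallback: invert the coupling polarity. Iododeboronation of 12 (NIS, or I2/NaOH, with retention) gives the (Z)‑vinyl iodide; this is coupled by Stille reaction (Pd/CuTC) with the 2‑trimethylstannyl alkene made from 14 and Me3SnSnMe3.

3. **Step 4 (with step 3).** The terminal vinyl group may over‑reduce, the thiazole sulfur may slow the catalyst, and the skipped enyne may isomerise.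
 Fallback: replace steps 3 and 4 with a single sp3–sp2 Stille coupling of chloromethylthiazole 4 with pre‑formed (Z)‑tributyl(penta‑1,4‑dien‑1‑yl)stannane, so the Z‑geometry is set before coupling and no hydrogenation is needed.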